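**Retrosynthetic overview**
1. Target ⇐ its octamethyl ether (global O‑demethylation as the last step).
2. Ring B lactone, aryl C8a'–O1' bond ⇐ a geminal diacid on C3' beside a 2,3,4,5‑tetramethoxyphenyl ring: dehydrogenative C–H lactonisation, then loss of CO2 and kinetic ketonisation set C3'.
3. C3–C3' ⇐ silyl ketene acetal of the ring A lactone + 5‑bromo Meldrum's acid carrying the C4' diarylmethyl group (radical addition sets C3).
4. C4 ⇐ 3,5‑dimethoxyphenol + 4‑methoxycinnamaldehyde (iminium Friedel–Crafts); C4' ⇐ 4‑methoxyphenylboronic acid + arylidene Meldrum's acid (rhodium‑catalysed arylation).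
5. Ring order: ring A lactone first (step 1), ring B lactone in step 8.

Assumption: primed locants denote the 5,6,7,8‑tetraoxygenated chromanone (ring B unit); the ligand enantiomer in step 4 is the one that gives (R)‑10, to be confirmed on the first run.

**Step 1**
Reactants: 1 3,5‑dimethoxyphenol; 2 (E)‑3‑(4‑methoxyphenyl)prop‑2‑enal
Product: 4 (4R)‑5,7‑dimethoxy‑4‑(4‑methoxyphenyl)chroman‑2‑one, via lactol 3 (not isolated)
Conditions: (R)‑α,α‑diphenylprolinol trimethylsilyl ether (20 mol%), PhCO2H (20 mol%), toluene, 0 °C; then PhI(OAc)2 (1.3 equiv), TEMPO (10 mol%), CH2Cl2, 25 °C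
Reagents that add atoms: none
Why: Iminium activation of the enal lets the phenol attack through its ortho carbon on the face away from the CPh2(OSiMe3) group (organocatalytic Friedel–Crafts alkylation/hemiacetalisation), which sets C4 as R, and the lactol is then oxidised to the lactone (TEMPO oxoammonium oxidation).

**Step 2**
Reactants: 5 1,2,3,4‑tetramethoxybenzene
Product: 6 2,3,4,5‑tetramethoxybenzaldehyde
Conditions: n‑BuLi, TMEDA, THF, 0 °C; then DMF; 1 M HCl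
Reagents that add atoms: N,N‑dimethylformamide, CN(C)C=O
Why: Directed ortho‑metalation at the only type of ring C–H (ortho to OMe) followed by formylation with DMF.

**Step 3**
Reactants: 6 2,3,4,5‑tetramethoxybenzaldehyde; 7 2,2‑dimethyl‑1,3‑dioxane‑4,6‑dione (Meldrum's acid)
Product: 8 2,2‑dimethyl‑5‑(2,3,4,5‑tetramethoxybenzylidene)‑1,3‑dioxane‑4,6‑dione
Conditions: pyrrolidine (10 mol%), AcOH (10 mol%), toluene, 25 °C
Reagents that add atoms: none
Why: Knoevenagel condensation of the very acidic methylene of Meldrum's acid with an aromatic aldehyde.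

**Step 4**
Reactants: 8 2,2‑dimethyl‑5‑(2,3,4,5‑tetramethoxybenzylidene)‑1,3‑dioxane‑4,6‑dione; 9 (4‑methoxyphenyl)boronic acid
Product: 10 5‑[(R)‑(4‑methoxyphenyl)(2,3,4,5‑tetramethoxyphenyl)methyl]‑2,2‑dimethyl‑1,3‑dioxane‑4,6‑dione
Conditions: [RhCl(C2H4)2]2 (2.5 mol%), 2,5‑diphenylbicyclo[2.2.2]octa‑2,5‑diene (5.5 mol%, whichever enantiomer gives (R)‑10), KOH (20 mol%), dioxane/H2O 10:1, 25 °C; then 1 M HCl
Reagents that add atoms: none
Why: Rhodium‑catalysed asymmetric conjugate addition of an arylboronic acid (Hayashi–Miyaura reaction) to a doubly activated alkylidene with only one ortho substituent; the chiral diene–rhodium aryl inserts one enantioface of the C=C bond and so sets C4' as R.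

**Step 5**
Reactants: 10 5‑[(R)‑(4‑methoxyphenyl)(2,3,4,5‑tetramethoxyphenyl)methyl]‑2,2‑dimethyl‑1,3‑dioxane‑4,6‑dione
Product: 11 5‑bromo‑5‑[(R)‑(4‑methoxyphenyl)(2,3,4,5‑tetramethoxyphenyl)methyl]‑2,2‑dimethyl‑1,3‑dioxane‑4,6‑dione
Conditions: NBS (1.05 equiv), Et3N (10 mol%), CH2Cl2, −40 to 0 °C
Reagents that add atoms: N‑bromosuccinimide, O=C1CCC(=O)N1Br
Why: Electrophilic α‑bromination of the Meldrum's acid enolate, which at low temperature is far faster than bromination of the methoxyarene rings; C4' is untouched.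

**Step 6**
Reactants: 4 (4R)‑5,7‑dimethoxy‑4‑(4‑methoxyphenyl)chroman‑2‑one; 11 5‑bromo‑5‑[(R)‑(4‑methoxyphenyl)(2,3,4,5‑tetramethoxyphenyl)methyl]‑2,2‑dimethyl‑1,3‑dioxane‑4,6‑dione
Product: 13 (3R,4R)‑3‑{5‑[(R)‑(4‑methoxyphenyl)(2,3,4,5‑tetramethoxyphenyl)methyl]‑2,2‑dimethyl‑4,6‑dioxo‑1,3‑dioxan‑5‑yl}‑5,7‑dimethoxy‑4‑(4‑methoxyphenyl)chroman‑2‑one, via silyl ketene acetal 12 (not isolated)
Conditions: 4 (1.5 equiv), LiN(SiMe3)2, THF, −78 °C, then Me3SiCl; solvent change to MeCN; 11 (1.0 equiv), fac‑Ir(ppy)3 (1 mol%), blue LED, 25 °C; H2O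
Reagents that add atoms: none
Why: Photoredox radical alkylation of a silyl ketene acetal (Giese‑type addition with radical–polar crossover): the excited iridium complex cleaves the C–Br bond of 11, the electrophilic tertiary radical adds to the electron‑rich C3 of 12 on the face opposite the pseudoaxial C4 aryl (3,4‑trans, C3 = R), and oxidation with loss of the silyl group returns the lactone.

**Step 7**
Reactants: 13 (3R,4R)‑3‑{5‑[(R)‑(4‑methoxyphenyl)(2,3,4,5‑tetramethoxyphenyl)methyl]‑2,2‑dimethyl‑4,6‑dioxo‑1,3‑dioxan‑5‑yl}‑5,7‑dimethoxy‑4‑(4‑methoxyphenyl)chroman‑2‑one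
Product: 15 2‑[(3R,4R)‑5,7‑dimethoxy‑4‑(4‑methoxyphenyl)‑2‑oxochroman‑3‑yl]‑2‑[(R)‑(4‑methoxyphenyl)(2,3,4,5‑tetramethoxyphenyl)methyl]propanedioic acid, via hydroxy triacid 14 (not isolated)
Conditions: LiOH (6 equiv), THF/H2O 3:1, 25 °C; then 2 M HCl to pH 1, 40 °C
Reagents that add atoms: water, O
Why: Saponification of the Meldrum's acid ring (acyl attack, loss of acetone); the ring A lactone opens too but C3 is then α to a carboxylate and does not epimerise, and on acidification the six‑membered lactone recloses in preference to any seven‑membered alternative.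

**Step 8**
Reactants: 15 2‑[(3R,4R)‑5,7‑dimethoxy‑4‑(4‑methoxyphenyl)‑2‑oxochroman‑3‑yl]‑2‑[(R)‑(4‑methoxyphenyl)(2,3,4,5‑tetramethoxyphenyl)methyl]propanedioic acid
Product: 17 (3R,4R)‑5,7‑dimethoxy‑4‑(4‑methoxyphenyl)‑3‑[(3S,4R)‑5,6,7,8‑tetramethoxy‑4‑(4‑methoxyphenyl)‑2‑oxochroman‑3‑yl]chroman‑2‑one, via carboxy lactone 16 (not isolated)
Conditions: PhI(OCOCF3)2 (1.05 equiv), (CF3)2CHOH, −20 °C, dark; then 60 °C
Reagents that add atoms: none
Why: Proposed new method: dehydrogenative malonic‑acid C–H lactonisation with decarboxylative ketonisation – PhI(OCOCF3)2 in (CF3)2CHOH oxidises only the most electron‑rich ring (the tetramethoxyphenyl group) to its radical cation, either of the two geminal carboxyls closes the six‑membered ring at the single free ortho C–H (new aryl C–O bond, fifth ring oxygen; attack at an OMe‑bearing carbon is reversible, whereas C–H attack ends in irreversible rearomatisation), and on warming the β‑carboxy lactone 16 loses CO2 through the cyclic six‑membered transition state to the ring B lactone enol, which, with C3–H eclipsing C3'–C4', carries the pseudoaxial C4' aryl and C4 on the same face and is protonated from the other, so that H3' ends trans to the C4' aryl (3',4'‑cis, C3' = S); closest known reaction types: PhI(OCOCF3)2‑mediated oxidative cyclisation of 3‑arylpropanoic acids to 3,4‑dihydrocoumarins and Zimmerman kinetic ketonisation after decarboxylation of cyclic malonic acids.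

**Step 9**
Reactants: 17 (3R,4R)‑5,7‑dimethoxy‑4‑(4‑methoxyphenyl)‑3‑[(3S,4R)‑5,6,7,8‑tetramethoxy‑4‑(4‑methoxyphenyl)‑2‑oxochroman‑3‑yl]chroman‑2‑one
Product: 18 (3R,4R)‑5,7‑dihydroxy‑4‑(4‑hydroxyphenyl)‑3‑[(3S,4R)‑5,6,7,8‑tetrahydroxy‑4‑(4‑hydroxyphenyl)‑2‑oxochroman‑3‑yl]chroman‑2‑one
Conditions: BBr3 (16 equiv), CH2Cl2, −78 to 0 °C, argon; then H2O, aq. Na2S2O4 work‑up
Reagents that add atoms: none
Why: Lewis‑acid cleavage of all eight aryl methyl ethers (BBr3 demethylation) under non‑basic conditions, so the contra‑thermodynamic cis C3' centre is not enolised; a lactone that opens transiently can only reclose onto an equivalent ortho hydroxyl of the locally symmetric tri‑ or pentahydroxyphenyl ring.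

**Compound list**
1 | 3,5‑dimethoxyphenol | COc1cc(O)cc(OC)c1 | starting material
2 | (E)‑3‑(4‑methoxyphenyl)prop‑2‑enal | COc1ccc(/C=C/C=O)cc1 | starting material
3 | (4R)‑5,7‑dimethoxy‑4‑(4‑methoxyphenyl)chroman‑2‑ol (both anomers) | OC1Oc2cc(OC)cc(OC)c2[C@@H](c2ccc(OC)cc2)C1 | intermediate (not isolated)
4 | (4R)‑5,7‑dimethoxy‑4‑(4‑methoxyphenyl)chroman‑2‑one | O=C1Oc2cc(OC)cc(OC)c2[C@@H](c2ccc(OC)cc2)C1 | intermediate
5 | 1,2,3,4‑tetramethoxybenzene | COc1ccc(OC)c(OC)c1OC | starting material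
6 | 2,3,4,5‑tetramethoxybenzaldehyde | COc1cc(C=O)c(OC)c(OC)c1OC | intermediate
7 | 2,2‑dimethyl‑1,3‑dioxane‑4,6‑dione | CC1(C)OC(=O)CC(=O)O1 | starting material
8 | 2,2‑dimethyl‑5‑(2,3,4,5‑tetramethoxybenzylidene)‑1,3‑dioxane‑4,6‑dione | COc1cc(C=C2C(=O)OC(C)(C)OC2=O)c(OC)c(OC)c1OC | intermediate
9 | (4‑methoxyphenyl)boronic acid | COc1ccc(cc1)B(O)O | starting material
10 | 5‑[(R)‑(4‑methoxyphenyl)(2,3,4,5‑tetramethoxyphenyl)methyl]‑2,2‑dimethyl‑1,3‑dioxane‑4,6‑dione | COc1ccc(cc1)[C@H](c1cc(OC)c(OC)c(OC)c1OC)C1C(=O)OC(C)(C)OC1=O | intermediate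
11 | 5‑bromo‑5‑[(R)‑(4‑methoxyphenyl)(2,3,4,5‑tetramethoxyphenyl)methyl]‑2,2‑dimethyl‑1,3‑dioxane‑4,6‑dione | COc1ccc(cc1)[C@H](c1cc(OC)c(OC)c(OC)c1OC)C1(Br)C(=O)OC(C)(C)OC1=O | intermediate
12 | (4R)‑5,7‑dimethoxy‑4‑(4‑methoxyphenyl)‑2‑[(trimethylsilyl)oxy]‑4H‑chromene | C[Si](C)(C)OC1=C[C@H](c2ccc(OC)cc2)c2c(OC)cc(OC)cc2O1 | intermediate (not isolated)
13 | (3R,4R)‑3‑{5‑[(R)‑(4‑methoxyphenyl)(2,3,4,5‑tetramethoxyphenyl)methyl]‑2,2‑dimethyl‑4,6‑dioxo‑1,3‑dioxan‑5‑yl}‑5,7‑dimethoxy‑4‑(4‑methoxyphenyl)chroman‑2‑one | O=C1Oc2cc(OC)cc(OC)c2[C@@H](c2ccc(OC)cc2)[C@@H]1C3(C(=O)OC(C)(C)OC3=O)[C@@H](c4cc(OC)c(OC)c(OC)c4OC)c4ccc(OC)cc4 | intermediate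
14 | (1R,3R,4R)‑4‑(2‑hydroxy‑4,6‑dimethoxyphenyl)‑1,4‑bis(4‑methoxyphenyl)‑1‑(2,3,4,5‑tetramethoxyphenyl)butane‑2,2,3‑tricarboxylic acid | OC(=O)[C@H]([C@H](c1ccc(OC)cc1)c1c(O)cc(OC)cc1OC)C(C(=O)O)(C(=O)O)[C@@H](c1cc(OC)c(OC)c(OC)c1OC)c1ccc(OC)cc1 | intermediate (not isolated)
15 | 2‑[(3R,4R)‑5,7‑dimethoxy‑4‑(4‑methoxyphenyl)‑2‑oxochroman‑3‑yl]‑2‑[(R)‑(4‑methoxyphenyl)(2,3,4,5‑tetramethoxyphenyl)methyl]propanedioic acid | O=C1Oc2cc(OC)cc(OC)c2[C@@H](c2ccc(OC)cc2)[C@@H]1C(C(=O)O)(C(=O)O)[C@@H](c4cc(OC)c(OC)c(OC)c4OC)c4ccc(OC)cc4 | intermediate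
16 | (4R)‑3‑[(3R,4R)‑5,7‑dimethoxy‑4‑(4‑methoxyphenyl)‑2‑oxochroman‑3‑yl]‑5,6,7,8‑tetramethoxy‑4‑(4‑methoxyphenyl)‑2‑oxochroman‑3‑carboxylic acid (both C3 epimers of this ring) | O=C1Oc2cc(OC)cc(OC)c2[C@@H](c2ccc(OC)cc2)[C@@H]1C3(C(=O)O)C(=O)Oc4c(OC)c(OC)c(OC)c(OC)c4[C@H]3c3ccc(OC)cc3 | intermediate (not isolated)
17 | (3R,4R)‑5,7‑dimethoxy‑4‑(4‑methoxyphenyl)‑3‑[(3S,4R)‑5,6,7,8‑tetramethoxy‑4‑(4‑methoxyphenyl)‑2‑oxochroman‑3‑yl]chroman‑2‑one | O=C1Oc2cc(OC)cc(OC)c2[C@@H](c2ccc(OC)cc2)[C@@H]1[C@H]1C(=O)Oc2c(OC)c(OC)c(OC)c(OC)c2[C@H]1c1ccc(OC)cc1 | intermediate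
18 | (3R,4R)‑5,7‑dihydroxy‑4‑(4‑hydroxyphenyl)‑3‑[(3S,4R)‑5,6,7,8‑tetrahydroxy‑4‑(4‑hydroxyphenyl)‑2‑oxochroman‑3‑yl]chroman‑2‑one | O=C1Oc2cc(O)cc(O)c2[C@@H](c2ccc(O)cc2)[C@@H]1[C@H]1C(=O)Oc2c(O)c(O)c(O)c(O)c2[C@H]1c1ccc(O)cc1 | target

**Step count and risks**
Total steps: 9. Longest linear sequence: 8 (steps 2 to 9, from 5).

The three steps most likely to fail:

Step 4. The ortho‑methoxy arylidene Meldrum's acid may hydrolyse (retro‑Knoevenagel) in the aqueous basic medium or give low enantioselectivity. The fallback sets out from 8: uncatalysed conjugate addition of 4‑MeOC6H4MgBr (THF, −20 °C) gives racemic 5‑[(4‑methoxyphenyl)(2,3,4,5‑tetramethoxyphenyl)methyl]‑2,2‑dimethyl‑1,3‑dioxane‑4,6‑dione F1. This acidic compound is resolved as its quinidine salt or by preparative chiral chromatography, the (S)‑enantiomer F2 is discarded, and the route is rejoined at 10.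

Step 6. The bond joins a quaternary to a tertiary carbon; bromine transfer from 11 to the ketene acetal or a 1,2‑aryl shift in the radical may compete. The fallback sets out from 4 and 10, leaves out step 5 and makes no new compound (F0): the lithium enolate of 4 and the lithium salt of 10 are formed together with LiN(SiMe3)2 in THF at −78 °C and oxidised with Fe(acac)3 (2 equiv) while warming to 25 °C (oxidative enolate heterocoupling, in which the lactone‑derived radical is captured by the stabilised enolate). The C–C bond again forms anti to the C4 aryl, and the route is rejoined at 13.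

Step 8 (the proposed new method). Attack at a methoxy‑bearing ring carbon, over‑oxidation of the product ring or erosion of the cis selectivity during ketonisation could spoil it. The fallback uses known chemistry and sets out from 15: thermal decarboxylation in pyridine at 100 °C gives (3R)‑2‑[(3R,4R)‑5,7‑dimethoxy‑4‑(4‑methoxyphenyl)‑2‑oxochroman‑3‑yl]‑3‑(4‑methoxyphenyl)‑3‑(2,3,4,5‑tetramethoxyphenyl)propanoic acid F3 as a mixture of C2 epimers. The known PhI(OCOCF3)2/BF3·OEt2 oxidative cyclisation of 3‑arylpropanoic acids (CH2Cl2, −40 °C) then closes ring B without stereocontrol at C3'. It gives 17 together with its C3' epimer, (3R,4R)‑5,7‑dimethoxy‑4‑(4‑methoxyphenyl)‑3‑[(3R,4R)‑5,6,7,8‑tetramethoxy‑4‑(4‑methoxyphenyl)‑2‑oxochroman‑3‑yl]chroman‑2‑one F4, which is removed by chromatography; the route is rejoined at 17.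

**Further compounds**
F1 | step 4 | racemic 5‑[(4‑methoxyphenyl)(2,3,4,5‑tetramethoxyphenyl)methyl]‑2,2‑dimethyl‑1,3‑dioxane‑4,6‑dione | COc1ccc(cc1)C(c1cc(OC)c(OC)c(OC)c1OC)C1C(=O)OC(C)(C)OC1=O
F2 | step 4 | 5‑[(S)‑(4‑methoxyphenyl)(2,3,4,5‑tetramethoxyphenyl)methyl]‑2,2‑dimethyl‑1,3‑dioxane‑4,6‑dione | COc1ccc(cc1)[C@@H](c1cc(OC)c(OC)c(OC)c1OC)C1C(=O)OC(C)(C)OC1=O
F0 | step 6 | none | none
F3 | step 8 | (3R)‑2‑[(3R,4R)‑5,7‑dimethoxy‑4‑(4‑methoxyphenyl)‑2‑oxochroman‑3‑yl]‑3‑(4‑methoxyphenyl)‑3‑(2,3,4,5‑tetramethoxyphenyl)propanoic acid (C2 epimers) | O=C1Oc2cc(OC)cc(OC)c2[C@@H](c2ccc(OC)cc2)[C@@H]1C(C(=O)O)[C@@H](c4cc(OC)c(OC)c(OC)c4OC)c4ccc(OC)cc4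
F4 | step 8 | (3R,4R)‑5,7‑dimethoxy‑4‑(4‑methoxyphenyl)‑3‑[(3R,4R)‑5,6,7,8‑tetramethoxy‑4‑(4‑methoxyphenyl)‑2‑oxochroman‑3‑yl]chroman‑2‑one | O=C1Oc2cc(OC)cc(OC)c2[C@@H](c2ccc(OC)cc2)[C@@H]1[C@@H]1C(=O)Oc2c(OC)c(OC)c(OC)c(OC)c2[C@H]1c1ccc(OC)cc1
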